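## Analysis of the target

Target 21 is a 20-membered oxa-bridged cyclophane. Ring A and ring B are joined twice: by a diaryl ether oxygen between A5 and B1, and by a saturated fourteen-carbon chain running from B6 (chain carbon C1) to A3 (chain carbon C14). The large ring therefore holds three atoms of ring A, the oxygen, two atoms of ring B and fourteen methylene groups.

Ring A carries a free hydroxyl at A1, in a 1,3,5-relationship with the chain and the ether oxygen. Ring B carries hydroxyls at B2 and B4, so it is a 1,2,4-trioxygenated arene whose ether carbon B1 is flanked by the B2 hydroxyl and the B6 chain. There is no stereocenter and no double bond outside the arenes, and the ring is too large for stable planar chirality, so no configuration has to be set.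

The sensitive parts are the phenols. The B1/B4 oxygen pair is hydroquinone-like and oxidises easily, so all three hydroxyls are carried as methyl ethers to the last step. Both rings are electron-rich enough to be attacked by electrophilic halogen and by strong oxidants.

The difficulty is the closure of a 20-membered ring through a chain that offers no functional group as a handle. The chain length must also be set exactly, because a homologue with one methylene more or less could hardly be separated from 21. A second problem is the diaryl ether at the doubly ortho-substituted carbon B1.

The strategy rests on the central bond C7–C8 of the chain. It has an identical heptamethylene arm on each side (C1–C7 on B6, C8–C14 on A3), so a sulfur atom placed between C7 and C8 can serve as a temporary, symmetric link and be removed again.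

## Retrosynthetic reasoning

**21 to 20 to 19.** The three O–CH3 bonds are restored first, giving 20. Methyl ethers survive every later condition of the route (palladium, peroxide, solid hydroxide, hydrogenation). A C7=C8 double bond is then introduced retrosynthetically, giving 19. Its geometry is irrelevant because hydrogenation removes it.

**19 to 16.** The C7=C8 bond is cut and a sulfonyl group is placed between the two carbons. This is the only bond of the chain whose two sides are the same, so both halves can come from one C7 building block, and the two α-methylene groups next to sulfur are equivalent. A macrocyclic C–C closure is thereby exchanged for C–S bond formation. The forward reaction must halogenate one α-carbon, close the three-membered episulfone and expel the sulfonyl unit, contracting the ring from 21 to 20 members.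

**16 to 14 to 13.** The S–O bonds are removed (sulfide 14), and then the two C–S bonds at C7 and C8 are cut, giving dibromide 13. Both carbons are unhindered primary centres and sulfur is a soft, strong nucleophile. The forward ring closure is a twofold SN2 reaction in which the second alkylation must be intramolecular, hence high dilution.

**13 to 12 to 11.** The C–Br bonds go back to C–OH (diol 12), and the hydroxyls go back to silyl ethers (11), so that the alcohol oxygen is masked during the C–C coupling.

**11 to 7 and 9.** The two aryl–alkyl bonds A3–C14 and B6–C1 are cut together, because the arms are identical and both rings can carry bromine at these positions. The forward reaction is a twofold coupling of dibromide 7 with the primary alkylborane 10 made from alkene 9. It gives saturated arms directly, and the number of chain carbons is fixed by the purchased alcohol 8, from which 9 is made by silylation.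

**7 to 5 and 6.** The diaryl ether is cut at A5–O, not at B1–O. Carbon B1 is flanked by two ortho substituents on an electron-rich ring and would be a poor arylating partner; it is better to let it carry the oxygen as phenol 5 and to bring ring A as boronic acid 6. The forward coupling must leave both C–Br bonds untouched, which calls for a copper-mediated oxidative coupling at room temperature and rules out palladium and hot Ullmann conditions.

**5 to 3 to 1.** The phenol oxygen at B1 is traced back to a formyl group (aldehyde 3), which an oxidative aryl migration converts into hydroxyl. The formyl group enters symmetric bromoarene 1 ortho to bromine and para to a methoxy group. The two positions ortho to bromine are equivalent, so only attack between the two methoxy groups competes.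

## Alternatives that were turned down

**Alternative 1:** Ring B is taken apart at B1–B6 and B2–B3. This leads to the open-chain aryloxymalonate A2, in which ring A carries the malonate on the A5 oxygen and a (CH2)14 tether ending in an (E)-methyl enone.

- Forward key step: NaOMe in MeOH at high dilution. The malonate carbon adds to the enone β-carbon, closing the 20-membered ring, and the methyl ketone enolate then attacks one ester to close ring B as the cyclohexane-1,3-dione A1.
- For it: the ether linkage is made by simple O-alkylation of a phenol and not by arylation of a hindered phenol. On this point it is stronger than the chosen route, whose step 3 is a crowded coupling. One operation also builds both the macrocycle and ring B.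
- Against it: the macrocyclisation is a reversible conjugate addition of a tertiary nucleophile to a β-alkyl enone and creates the fully substituted carbon B1. At millimolar concentration it has to compete with intermolecular addition, methoxide addition and enone self-condensation. A1 still needs loss of the ester carbon, dehydrogenation of ring B to the aromatic level and O-demethylation, and the dehydrogenation of a 2-aryloxy-1,3-dione is harsh. A2 needs a C14 chain with two different ends, built linearly.
- Comparison: the chosen route buys both rings aromatic, closes the ring irreversibly and needs no change of oxidation level on ring B.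

**Alternative 2:** Unsaturation is imagined next to both rings and the chain is cut at C1=C2 and C13=C14. This gives the divinyl diaryl ether A3 and cyclododecene A4, which supplies C2 to C13.

- Forward key step: A3 and A4 with the second-generation Grubbs catalyst RuCl2(=CHPh)(PCy3)(H2IMes) at high dilution should give the macrocyclic 1,13-diene A5, with loss of the two terminal methylene groups. Hydrogenation of A5 gives 20.
- For it: step economy. A3 is one step from dibromide 7, and the whole chain is bought as one ring. This route would be several steps shorter than the chosen one and is clearly stronger on that point.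
- Against it: nothing in A3 selects the insertion of exactly one unit of A4. A4 is a low-strain cycloalkene whose ring opening is reversible, so ring-opening polymerisation of A4, insertion of two or more units of A4, coupling of two molecules of A3 and open-chain cross products all compete, and the outcome is statistical. The high dilution needed for the ring slows the cross-metathesis it depends on, and the vinyl group at B6 sits next to the aryloxy group.
- Comparison: the chosen route pays with more steps. In return every chain atom is placed by a defined bond formation and the ring is closed by an irreversible SN2 reaction.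

**Alternative 3:** Ring A is taken apart at A1–A6 and A4–A5. This leads to A6, in which ring B carries an ethynyl ether at B1 and the (CH2)14 chain ends in a 3-substituted cyclobutenone.

- Forward key step: heating A6 at high dilution opens the cyclobutenone to vinylketene A7. A7 adds to the alkyne, the new four-membered ring opens, a 6π closure follows and tautomerisation gives A8, the target with ring B still as its dimethyl ether. Ring A and the macrocycle close together.
- For it: the 1,3,5-pattern of ring A is set by the mechanism, the diaryl ether arises without any aryl–oxygen coupling, and the A1 hydroxyl is delivered free. On convergence of the end game it is stronger than the chosen route.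
- Against it: the [2+2] capture of A7 by the alkyne becomes a macrocyclisation across fourteen methylene groups. A7 is short-lived and at high dilution has other fates, such as dimerisation and capture by traces of nucleophiles. The aryl ethynyl ether has to be made on a doubly ortho-substituted phenol and is prone to hydration and polymerisation. The cyclobutenone has to be built at the end of a C14 chain with two different ends, which makes the preparation of A6 long.
- Comparison: the chosen route uses robust functional groups throughout and concentrates its risk in one known reaction type.

Key step: step 10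

## Route

Remark on the chemistry: 21 is achiral. The stereocenters of the transient compounds 15, 17 and 18 and the geometry of the double bond in 19 are not controlled; all of them are gone after step 11, and these compounds are drawn without configuration.

Step 1
Reactants: 1 1-bromo-3,5-dimethoxybenzene
Product: 3 2-bromo-4,6-dimethoxybenzaldehyde, via iminium chloride 2 (not isolated)
Conditions: POCl3 (2.0 equiv), DMF, 0 °C → 90 °C; then H2O, 0 °C
Reagents that add atoms: N,N-dimethylformamide, CN(C)C=O (formyl carbon); water, O (carbonyl oxygen)
Why: Vilsmeier–Haack formylation; the chloroiminium ion attacks para to one methoxy group and ortho to the other (the two positions ortho to bromine are equivalent), the site between the two methoxy groups being more crowded, and hydrolysis of iminium salt 2 should release aldehyde 3.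

Step 2
Reactants: 3 2-bromo-4,6-dimethoxybenzaldehyde
Product: 5 2-bromo-4,6-dimethoxyphenol, via aryl formate 4 (not isolated)
Conditions: mCPBA (1.3 equiv), CH2Cl2, 0 °C → rt; then K2CO3 (0.1 equiv), MeOH, rt
Reagents that add atoms: 3-chloroperoxybenzoic acid (mCPBA), OOC(=O)c1cccc(Cl)c1
Why: Baeyer–Villiger (Dakin-type) oxidation; the aryl group, activated by an ortho and a para methoxy donor, migrates in preference to hydride to give formate 4, which shields the oxygen from the peracid until it is methanolysed to phenol 5.

Step 3
Reactants: 5 2-bromo-4,6-dimethoxyphenol; 6 (3-bromo-5-methoxyphenyl)boronic acid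
Product: 7 1-bromo-2-(3-bromo-5-methoxyphenoxy)-3,5-dimethoxybenzene
Conditions: Cu(OAc)2 (1.0 equiv), pyridine (5 equiv), 4 Å molecular sieves, CH2Cl2, O2 (1 atm), rt
Reagents that add atoms: none
Why: Chan–Lam oxidative O-arylation; transmetalation of the boronic acid to divalent copper, binding of the phenoxide and reductive elimination from a trivalent copper intermediate form the A5–O bond at room temperature, where neither C–Br bond reacts, and the sieves keep the boronic acid from being turned into a phenol.

Step 4
Reactants: 8 hept-6-en-1-ol
Product: 9 tert-butyl(hept-6-en-1-yloxy)dimethylsilane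
Conditions: TBSCl (1.1 equiv), imidazole (2.0 equiv), CH2Cl2, 0 °C → rt
Reagents that add atoms: tert-butyldimethylsilyl chloride, CC(C)(C)[Si](C)(C)Cl
Why: Standard imidazole-mediated silylation of a primary alcohol; the silyl ether keeps the hydroxyl from consuming borane in step 5.

Step 5
Reactants: 9 tert-butyl(hept-6-en-1-yloxy)dimethylsilane; 7 1-bromo-2-(3-bromo-5-methoxyphenoxy)-3,5-dimethoxybenzene
Product: 11 1-[7-(tert-butyldimethylsilyloxy)heptyl]-2-{3-[7-(tert-butyldimethylsilyloxy)heptyl]-5-methoxyphenoxy}-3,5-dimethoxybenzene, via alkylborane 10 (not isolated)
Conditions: 9 (3.0 equiv), 9-BBN-H dimer (1.5 equiv), THF, 0 °C → rt; then 7, PdCl2(dppf) (10 mol %), K3PO4 (3 M aq, 6 equiv), THF/DMF, 65 °C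
Reagents that add atoms: none
Why: Anti-Markovnikov hydroboration of the terminal alkene gives primary alkylborane 10, and a twofold B-alkyl Suzuki–Miyaura coupling (oxidative addition of zerovalent palladium to each C–Br bond, base-assisted transfer of the primary alkyl group, reductive elimination) attaches both saturated C7 arms; the wide bite angle of dppf favours reductive elimination over β-hydride elimination.

Step 6
Reactants: 11 1-[7-(tert-butyldimethylsilyloxy)heptyl]-2-{3-[7-(tert-butyldimethylsilyloxy)heptyl]-5-methoxyphenoxy}-3,5-dimethoxybenzene
Product: 12 7-{2-[3-(7-hydroxyheptyl)-5-methoxyphenoxy]-3,5-dimethoxyphenyl}heptan-1-ol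
Conditions: CSA (0.1 equiv), MeOH/CH2Cl2 (1:1), rt
Reagents that add atoms: none
Why: Acid-catalysed methanolysis of primary silyl ethers; the aryl methyl ethers and the diaryl ether are inert to catalytic sulfonic acid at room temperature.

Step 7
Reactants: 12 7-{2-[3-(7-hydroxyheptyl)-5-methoxyphenoxy]-3,5-dimethoxyphenyl}heptan-1-ol
Product: 13 1-(7-bromoheptyl)-2-[3-(7-bromoheptyl)-5-methoxyphenoxy]-3,5-dimethoxybenzene
Conditions: CBr4 (2.6 equiv), PPh3 (2.6 equiv), CH2Cl2, 0 °C → rt
Reagents that add atoms: carbon tetrabromide, BrC(Br)(Br)Br
Why: Appel reaction; each hydroxyl is activated on phosphorus and displaced by bromide in an SN2 step at a primary carbon, and since no electrophilic bromine is formed the electron-rich rings should not be brominated.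

Step 8
Reactants: 13 1-(7-bromoheptyl)-2-[3-(7-bromoheptyl)-5-methoxyphenoxy]-3,5-dimethoxybenzene
Product: 14 the 21-membered cyclic sulfide in which one sulfur atom joins the two heptamethylene arms of the tri-O-methyl diaryl ether (arms on B6 and A3)
Conditions: Na2S·9H2O (1.05 equiv) in EtOH/H2O and 13 in THF, both added by syringe pump over 10 h to EtOH at 75 °C (end concentration about 2 mM), Ar
Reagents that add atoms: sodium sulfide (used as Na2S·9H2O), [Na+].[Na+].[S-2]
Why: Twofold SN2 thioetherification under high dilution; after the first S-alkylation the second C–S bond forms intramolecularly at an unhindered primary carbon, and a 21-membered ring has no transannular strain to oppose closure.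

Step 9
Reactants: 14 the 21-membered cyclic sulfide
Product: 16 the 21-membered cyclic sulfone (sulfonyl group between the two heptamethylene arms; rings A and B as in 14), via sulfoxide 15 (not isolated)
Conditions: H2O2 (30% aq, 5 equiv), (NH4)6Mo7O24·4H2O (10 mol %), EtOH/THF, 0 °C → rt
Reagents that add atoms: hydrogen peroxide, OO
Why: Molybdate-catalysed peroxide oxidation of a dialkyl sulfide through sulfoxide 15 to the sulfone; the peroxomolybdate transfers oxygen to sulfur far faster than to arenes, so the electron-rich rings should stay intact.

Step 10
Reactants: 16 the 21-membered cyclic sulfone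
Product: 19 the 20-membered carbocyclic C7=C8 alkene (tri-O-methyl, E/Z mixture), via α-bromo sulfone 17 (not isolated), via episulfone 18 (not isolated)
Conditions: KOH/Al2O3 (about 15 equiv KOH), CBr2F2 (10 equiv), t-BuOH/CH2Cl2, 0 °C → rt
Reagents that add atoms: none
Why: This is the Ramberg–Bäcklund reaction in its one-flask halogenative form, a reaction type established for macrocyclic dialkyl sulfones. KOH on alumina deprotonates one α-methylene of 16 and the carbanion takes bromine from CBr2F2 to give α-bromo sulfone 17; the CBrF2 anion left behind breaks down to bromide and difluorocarbene, which is too unreactive to add to a dialkyl alkene under these conditions. Deprotonation of 17 at the α′-carbon and intramolecular displacement of bromide (a 3-exo-tet 1,3-elimination) gives episulfone 18. 18 loses SO2 and leaves the C7=C8 double bond of 19. The 20-membered carbocycle is therefore not closed by a macrocyclisation: the only ring-forming event is the three-membered closure inside the existing 21-membered ring, followed by a one-atom ring contraction, so no dilution is needed. No lasting stereocenter is formed, since the stereocenters of 17 and 18 vanish on extrusion and the alkene geometry is erased in step 11. The step needs mono-halogenation at an α-carbon and nothing else: both α-carbons are CH2 groups that lead to the same alkene, closure of 17 to 18 is intramolecular and should outrun a second bromination, and bromine is transferred only to carbanions, which spares the arenes. The position of the new C–C bond is fixed by where the sulfur sits, that is by the two C7 arms that come from 8.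

Step 11
Reactants: 19 the 20-membered C7=C8 alkene
Product: 20 the saturated 20-membered macrocycle as its tri-O-methyl ether (methoxy at A1, B2 and B4)
Conditions: H2 (1 atm), 10% Pd on carbon, EtOAc, rt
Reagents that add atoms: none
Why: Heterogeneous hydrogenation of a 1,2-dialkyl alkene; both alkene isomers converge on the same saturated chain, aryl ethers are not cleaved under these conditions, and the substrate no longer contains sulfur that could poison the catalyst.

Step 12
Reactants: 20 the saturated tri-O-methyl macrocycle
Product: 21 the target, the 20-membered diaryl ether macrocycle with hydroxyls at A1, B2 and B4 (CNP0173380.0)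
Conditions: BBr3 (6 equiv), CH2Cl2, −78 °C → rt; then H2O, 0 °C
Reagents that add atoms: none
Why: Lewis-acid cleavage of aryl methyl ethers; boron binds each ether oxygen and bromide attacks the methyl group in an SN2 step, while the diaryl ether has no sp3 carbon on oxygen and stays intact, and aqueous work-up frees the three phenols.

## Compound list

1 | 1-bromo-3,5-dimethoxybenzene | COc1cc(Br)cc(OC)c1 | starting material
2 | N-[(2-bromo-4,6-dimethoxyphenyl)methylidene]-N-methylmethanaminium chloride | COc1cc(Br)c(C=[N+](C)C)c(OC)c1.[Cl-] | intermediate (not isolated)
3 | 2-bromo-4,6-dimethoxybenzaldehyde | COc1cc(Br)c(C=O)c(OC)c1 | intermediate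
4 | 2-bromo-4,6-dimethoxyphenyl formate | COc1cc(Br)c(OC=O)c(OC)c1 | intermediate (not isolated)
5 | 2-bromo-4,6-dimethoxyphenol | COc1cc(Br)c(O)c(OC)c1 | intermediate
6 | (3-bromo-5-methoxyphenyl)boronic acid | COc1cc(Br)cc(B(O)O)c1 | starting material
7 | 1-bromo-2-(3-bromo-5-methoxyphenoxy)-3,5-dimethoxybenzene | COc1cc(Br)cc(c1)Oc1c(OC)cc(OC)cc1Br | intermediate
8 | hept-6-en-1-ol | OCCCCCC=C | starting material
9 | tert-butyl(hept-6-en-1-yloxy)dimethylsilane | CC(C)(C)[Si](C)(C)OCCCCCC=C | intermediate
10 | 9-[7-(tert-butyldimethylsilyloxy)heptyl]-9-borabicyclo[3.3.1]nonane | CC(C)(C)[Si](C)(C)OCCCCCCCB1C2CCCC1CCC2 | intermediate (not isolated)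
11 | 1-[7-(tert-butyldimethylsilyloxy)heptyl]-2-{3-[7-(tert-butyldimethylsilyloxy)heptyl]-5-methoxyphenoxy}-3,5-dimethoxybenzene | COc1cc(CCCCCCCO[Si](C)(C)C(C)(C)C)cc(c1)Oc1c(OC)cc(OC)cc1CCCCCCCO[Si](C)(C)C(C)(C)C | intermediate
12 | 7-{2-[3-(7-hydroxyheptyl)-5-methoxyphenoxy]-3,5-dimethoxyphenyl}heptan-1-ol | COc1cc(CCCCCCCO)cc(c1)Oc1c(OC)cc(OC)cc1CCCCCCCO | intermediate
13 | 1-(7-bromoheptyl)-2-[3-(7-bromoheptyl)-5-methoxyphenoxy]-3,5-dimethoxybenzene | COc1cc(CCCCCCCBr)cc(c1)Oc1c(OC)cc(OC)cc1CCCCCCCBr | intermediate
14 | 21-membered cyclic sulfide, tri-O-methyl | COc1cc2cc(c1)Oc1c(OC)cc(OC)cc1CCCCCCCSCCCCCCC2 | intermediate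
15 | 21-membered cyclic sulfoxide, tri-O-methyl, racemic at sulfur, drawn without configuration | COc1cc2cc(c1)Oc1c(OC)cc(OC)cc1CCCCCCCS(=O)CCCCCCC2 | intermediate (not isolated)
16 | 21-membered cyclic sulfone, tri-O-methyl | COc1cc2cc(c1)Oc1c(OC)cc(OC)cc1CCCCCCCS(=O)(=O)CCCCCCC2 | intermediate
17 | α-bromo derivative of sulfone 16 (bromine on either α-carbon, one regioisomer drawn, racemic, drawn without configuration) | COc1cc2cc(c1)Oc1c(OC)cc(OC)cc1CCCCCCC(Br)S(=O)(=O)CCCCCCC2 | intermediate (not isolated)
18 | episulfone (thiirane 1,1-dioxide spanning C7 and C8, cis/trans mixture drawn without configuration) | COc1cc2cc(c1)Oc1c(OC)cc(OC)cc1CCCCCCC3C(CCCCCC2)S3(=O)=O | intermediate (not isolated)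
19 | 20-membered macrocyclic C7=C8 alkene, tri-O-methyl, E/Z mixture drawn without geometry | COc1cc2cc(c1)Oc1c(OC)cc(OC)cc1CCCCCCC=CCCCCCC2 | intermediate
20 | saturated 20-membered macrocycle, tri-O-methyl ether of the target | COc1cc2cc(c1)Oc1c(OC)cc(OC)cc1CCCCCCCCCCCCCC2 | intermediate
21 | CNP0173380.0, 20-membered diaryl ether macrocycle with hydroxyls at A1, B2 and B4 | Oc1cc2cc(c1)Oc1c(O)cc(O)cc1CCCCCCCCCCCCCC2 | target

## Step count and least certain steps

Total: 12 steps. Longest linear sequence: 11 steps (steps 1, 2, 3 and 5 to 12, from 1); step 4 is a one-step side branch that joins at step 5.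

**Step 10 (key step).** Two things are most likely to go wrong. The unactivated dialkyl sulfone may be deprotonated too slowly on the solid base, so that the reaction stalls. Or halogenation may run past the mono-bromo stage before the 1,3-elimination takes place, which ends in bromoalkenes after extrusion. The fallback closes the ring at the same bond without sulfur. It sets out from diol 12 and comes back at alkene 19. Oxidation of both primary alcohols with Dess–Martin periodinane in CH2Cl2 should give 7-{2-[3-methoxy-5-(7-oxoheptyl)phenoxy]-3,5-dimethoxyphenyl}heptanal F1. An intramolecular McMurry coupling (TiCl3(DME)1.5, Zn–Cu couple, DME, reflux, slow addition) would then join the two formyl carbons reductively on low-valent titanium as C7=C8, giving 19 as an E/Z mixture.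

**Step 8.** Intermolecular S-alkylation may outpace ring closure and lead to oligomers, and a local excess of sulfide may convert both chain ends to thiolate, after which no closure is possible. The fallback makes the closure unimolecular. It sets out from dibromide 13 and comes back at sulfide 14. Substitution with a deficit of KSAc (0.8 equiv, DMF, rt) should give S-(7-{3-[2-(7-bromoheptyl)-4,6-dimethoxyphenoxy]-5-methoxyphenyl}heptyl) ethanethioate F2 together with its regioisomer (thioacetate on the ring B arm). Both lead to the same ring, and they can be separated from recovered 13 and recycled. Slow addition of this material to K2CO3 in degassed MeOH/THF at high dilution would cleave the thioester to 7-{3-[2-(7-bromoheptyl)-4,6-dimethoxyphenoxy]-5-methoxyphenyl}heptane-1-thiol F3, whose thiolate closes onto the remaining bromide to give 14.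

**Step 3.** O-arylation of a phenol flanked by bromine and methoxy may be slow. That leaves time for oxidation or protodeboronation of the boronic acid and for copper-mediated oxidation of the electron-rich phenol. The fallback is a metal-free arylation with a diaryliodonium salt. It sets out from phenol 5 and comes back at diaryl ether 7. Oxidation of 1-bromo-3-iodo-5-methoxybenzene F4 with mCPBA and TsOH·H2O in the presence of 1,3,5-trimethoxybenzene should give (3-bromo-5-methoxyphenyl)(2,4,6-trimethoxyphenyl)iodonium 4-methylbenzenesulfonate F5. With K2CO3 in THF at rt to 40 °C, the phenoxide of 5 should take up the less electron-rich aryl group of F5 selectively, which is known to work for hindered phenols and leaves the C–Br bonds alone.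

**Step 5.** The second coupling, at the ring B bromide next to the aryloxy group, may be incomplete, with protodebromination and β-hydride elimination of the alkylpalladium species as side reactions. The fallback brings in the arms as alkynes and needs no silyl protection. It sets out from dibromide 7 and comes back at diol 12. A twofold copper-free Sonogashira coupling with hept-6-yn-1-ol F6 (PdCl2(MeCN)2, XPhos, Cs2CO3, MeCN, 80 °C) should give 7-{2-[3-(7-hydroxyhept-1-yn-1-yl)-5-methoxyphenoxy]-3,5-dimethoxyphenyl}hept-6-yn-1-ol F7. Hydrogenation (H2, 10% Pd on carbon, EtOAc/EtOH) would saturate both triple bonds to give 12.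

## Further compounds

F1 | step 10 | 7-{2-[3-methoxy-5-(7-oxoheptyl)phenoxy]-3,5-dimethoxyphenyl}heptanal | COc1cc(CCCCCCC=O)cc(c1)Oc1c(OC)cc(OC)cc1CCCCCCC=O
F2 | step 8 | S-(7-{3-[2-(7-bromoheptyl)-4,6-dimethoxyphenoxy]-5-methoxyphenyl}heptyl) ethanethioate (one of two regioisomers drawn) | COc1cc(CCCCCCCSC(C)=O)cc(c1)Oc1c(OC)cc(OC)cc1CCCCCCCBr
F3 | step 8 | 7-{3-[2-(7-bromoheptyl)-4,6-dimethoxyphenoxy]-5-methoxyphenyl}heptane-1-thiol (one of two regioisomers drawn) | COc1cc(CCCCCCCS)cc(c1)Oc1c(OC)cc(OC)cc1CCCCCCCBr
F4 | step 3 | 1-bromo-3-iodo-5-methoxybenzene | COc1cc(Br)cc(I)c1
F5 | step 3 | (3-bromo-5-methoxyphenyl)(2,4,6-trimethoxyphenyl)iodonium 4-methylbenzenesulfonate | COc1cc(Br)cc(c1)[I+]c1c(OC)cc(OC)cc1OC.Cc1ccc(cc1)S(=O)(=O)[O-]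
F6 | step 5 | hept-6-yn-1-ol | OCCCCCC#C
F7 | step 5 | 7-{2-[3-(7-hydroxyhept-1-yn-1-yl)-5-methoxyphenoxy]-3,5-dimethoxyphenyl}hept-6-yn-1-ol | COc1cc(C#CCCCCCO)cc(c1)Oc1c(OC)cc(OC)cc1C#CCCCCCO
A1 | alternative 1 | macrocyclic 4-aryloxy-4-(methoxycarbonyl)-5-alkylcyclohexane-1,3-dione, mixture of diastereomers drawn without configuration | COc1cc2cc(c1)OC1(C(=O)OC)C(=O)CC(=O)CC1CCCCCCCCCCCCCC2
A2 | alternative 1 | dimethyl 2-{3-methoxy-5-[(15E)-17-oxooctadec-15-en-1-yl]phenoxy}propanedioate | COc1cc(CCCCCCCCCCCCCC/C=C/C(C)=O)cc(OC(C(=O)OC)C(=O)OC)c1
A3 | alternative 2 | 1-ethenyl-2-(3-ethenyl-5-methoxyphenoxy)-3,5-dimethoxybenzene | COc1cc(C=C)cc(c1)Oc1c(OC)cc(OC)cc1C=C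
A4 | alternative 2 | cyclododecene, drawn without geometry | C1=CCCCCCCCCCC1
A5 | alternative 2 | macrocyclic 1,13-diene, tri-O-methyl, E/Z mixture drawn without geometry | COc1cc2cc(c1)Oc1c(OC)cc(OC)cc1C=CCCCCCCCCCCCC=C2
A6 | alternative 3 | 3-{14-[2-(ethynyloxy)-3,5-dimethoxyphenyl]tetradecyl}cyclobut-2-en-1-one | C#COc1c(OC)cc(OC)cc1CCCCCCCCCCCCCCC1=CC(=O)C1
A7 | alternative 3 | 3-{14-[2-(ethynyloxy)-3,5-dimethoxyphenyl]tetradecyl}buta-1,3-dien-1-one (vinylketene) | O=C=CC(=C)CCCCCCCCCCCCCCc1cc(OC)cc(OC)c1OC#C
A8 | alternative 3 | the target with the ring B hydroxyls as methyl ethers | Oc1cc2cc(c1)Oc1c(OC)cc(OC)cc1CCCCCCCCCCCCCC2
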